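Ring C of the chroman-4-one (O1, C2, C3, C4, C4a, C8a) is cut at O1–C2 and C3–C4. Ring A then arrives as a salicylaldehyde that already holds O1, C8a, C4a and C4, and ring B as a two-carbon sulfonium unit whose C2 accepts the phenoxide and whose C3 becomes a benzylic ylide. One vinylsulfonium annulation joins the two, closing ring C and a cis-fused C3–C4 epoxide under control of a twofold-symmetric thiolane. Its precursors are the 5-prenylsalicylaldehyde and a 2-bromo-1-arylethyl thiolanium salt whose ring B phenol is a triisopropylsilyl ether. A hydride shift from C4 to C3 then converts the epoxide into the (S)-ketone.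

Key step: step 8

Assumption: the trans-thiolane 11 is defined as the enantiomer that leads to the (3S,4R)-epoxide; the sense of induction at a fully substituted ylide carbon cannot be predicted with confidence, so the sulfide enantiomer (same two steps for either, from the corresponding hexane-2,5-diol) is chosen by trial in the first annulation. Chroman-4-one numbering (O1, C2, C3, C4, ring B on C3) is used for all bicyclic compounds.

Step 1
Reactants: 1 5-bromo-2-hydroxy-4-methoxybenzaldehyde; 2 tributyl(3-methylbut-2-enyl)stannane
Product: 3 2-hydroxy-4-methoxy-5-(3-methylbut-2-enyl)benzaldehyde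
Conditions: Pd(PPh3)4 (5 mol %), DMF, 100 °C
Reagents that add atoms: none
Why: Stille coupling (zerovalent palladium) of an aryl bromide with an allylic stannane tolerates the free phenol and the aldehyde, and transfer of the prenyl group through its CH2 terminus should place the linear 3-methylbut-2-enyl group at C5.

Step 2
Reactants: 4 paeonol [1-(2-hydroxy-4-methoxyphenyl)ethanone]
Product: 5 1-[4-methoxy-2-(triisopropylsilyloxy)phenyl]ethanone
Conditions: TIPSCl, imidazole, DMAP (cat.), DMF, 40 °C
Reagents that add atoms: chlorotriisopropylsilane, CC(C)[Si](Cl)(C(C)C)C(C)C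
Why: Imidazole-promoted O-silylation of the phenol; the triisopropylsilyl ether is chosen because, unlike smaller silyl ethers, it should withstand HBF4 in step 7, the phenoxide and amidine base of step 8 (no silyl transfer to oxygen or to the ylide carbon) and BF3 in step 9, while its bulk keeps the ring B oxygen from attacking C4 of the later epoxide.

Step 3
Reactants: 5 1-[4-methoxy-2-(triisopropylsilyloxy)phenyl]ethanone
Product: 7 2-bromo-1-[4-methoxy-2-(triisopropylsilyloxy)phenyl]ethanone, via trimethylsilyl enol ether 6 (not isolated)
Conditions: LiN(SiMe3)2, Me3SiCl, THF, −78 °C; then NBS, −78 → 0 °C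
Reagents that add atoms: N-bromosuccinimide, O=C1CCC(=O)N1Br (chlorotrimethylsilane, C[Si](C)(C)Cl, supplies only the silyl group of 6, which is lost again)
Why: Kinetic enolisation with internal silyl quench followed by electrophilic bromination of the silyl enol ether gives the phenacyl bromide without free HBr, so neither the electron-rich ring nor the aryl silyl ether should be attacked.

Step 4
Reactants: 7 2-bromo-1-[4-methoxy-2-(triisopropylsilyloxy)phenyl]ethanone
Product: 8 rac-2-bromo-1-[4-methoxy-2-(triisopropylsilyloxy)phenyl]ethanol
Conditions: NaBH4, MeOH/THF, −20 °C; aq. NH4Cl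
Reagents that add atoms: none
Why: Borohydride reduction of the α-bromo ketone at low temperature should stop at the bromohydrin before the alkoxide closes to an oxirane; the new carbinol centre is left racemic because it becomes sp2 in step 8.

Step 5
Reactants: 9 hexane-2,5-diol (one enantiomer, not meso)
Product: 10 hexane-2,5-diyl dimethanesulfonate (one enantiomer)
Conditions: MsCl, Et3N, CH2Cl2, 0 °C
Reagents that add atoms: methanesulfonyl chloride, CS(=O)(=O)Cl
Why: Sulfonylation of both secondary alcohols (mesylate formation) takes place at oxygen and leaves both carbon configurations untouched.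

Step 6
Reactants: 10 hexane-2,5-diyl dimethanesulfonate (one enantiomer)
Product: 11 trans-2,5-dimethylthiolane
Conditions: Na2S·9H2O, EtOH, 20 → 40 °C
Reagents that add atoms: sodium sulfide, [Na+].[Na+].[S-2]
Why: Thioether synthesis by double SN2 displacement, the second one a 5-exo-tet ring closure, inverts both centres and should give the twofold-symmetric trans-sulfide.

Step 7
Reactants: 8 rac-2-bromo-1-[4-methoxy-2-(triisopropylsilyloxy)phenyl]ethanol; 11 trans-2,5-dimethylthiolane
Product: 12 trans-1-{2-bromo-1-[4-methoxy-2-(triisopropylsilyloxy)phenyl]ethyl}-2,5-dimethylthiolanium tetrafluoroborate (both epimers at the benzylic carbon)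
Conditions: HBF4·OEt2, CH2Cl2, −20 → 0 °C; Et2O (precipitation)
Reagents that add atoms: tetrafluoroboric acid (diethyl ether complex), [H+].F[B-](F)(F)F
Why: Acid-mediated dehydrative S-alkylation (SN1): the benzylic cation stabilised by the para-methoxy and ortho-silyloxy groups is trapped by the sulfide, whose twofold symmetry means sulfur is not a stereocentre, and the non-nucleophilic counter-ion cannot reverse the alkylation.

Step 8
Reactants: 3 2-hydroxy-4-methoxy-5-(3-methylbut-2-enyl)benzaldehyde; 12 trans-1-{2-bromo-1-[4-methoxy-2-(triisopropylsilyloxy)phenyl]ethyl}-2,5-dimethylthiolanium tetrafluoroborate (thiolane enantiomer chosen for the configuration of 16)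
Product: 16 (3S,4R)-3,4-epoxy-7-methoxy-3-[4-methoxy-2-(triisopropylsilyloxy)phenyl]-6-(3-methylbut-2-enyl)chromane, via vinylsulfonium tetrafluoroborate 13 (not isolated), via sulfonium ylide 14 (not isolated), via alkoxide betaine 15 (not isolated)
Conditions: DBU (2.2 equiv), CH2Cl2, −40 → 0 °C
Reagents that add atoms: none
Why: Proposed new method: DBU removes HBr from 12 through its benzylic ylide (E1cB) to give the 1-arylvinylsulfonium ion 13, the phenoxide of 3 adds to the CH2 terminus (bond O1–C2) to give the aryl-stabilised ylide 14, carbon C3 of 14 adds to the tethered aldehyde (bond C3–C4) to give betaine 15, and the C4 alkoxide displaces the thiolane from C3 with inversion (bond O–C3). The closest known reaction types are the epoxy-annulation of hydroxy and amino carbonyl compounds with unsubstituted vinylsulfonium salts generated in the flask from bromoethylsulfonium salts (chiral sulfides included) and the Corey–Chaykovsky epoxidation of aldehydes by benzylic sulfonium ylides; new here is a vinylsulfonium ion that carries an aryl group on the sulfur-bearing carbon and so leads to a fully substituted ylide carbon. Ring C closes by 6-exo-trig attack of C3 on the carbonyl group and the oxirane by 3-exo-tet displacement at C3. C3 is set by the twofold-symmetric trans-thiolane, whose two methyl groups make the faces of the ylide carbon unequal, and C4 follows from C3 because the alkoxide can reach C3 only anti to sulfur, which allows nothing but the cis-fused epoxide, while the betaine of the other relative configuration should revert to 14. The step needs O-alkylation of the phenoxide ahead of other nucleophiles and one ylide face: the first is secured by the electrophilic CH2 terminus of 13, the non-nucleophilic tetrafluoroborate and the six-membered intramolecular delivery of the aldehyde, the second rests on the sulfide and is to be verified on 16 before the route continues.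

Step 9
Reactants: 16 (3S,4R)-3,4-epoxy-7-methoxy-3-[4-methoxy-2-(triisopropylsilyloxy)phenyl]-6-(3-methylbut-2-enyl)chromane
Product: 17 (3S)-7-methoxy-3-[4-methoxy-2-(triisopropylsilyloxy)phenyl]-6-(3-methylbut-2-enyl)chroman-4-one
Conditions: BF3·OEt2 (0.2 equiv), CH2Cl2, −78 °C; pH 7 buffer
Reagents that add atoms: none
Why: Meinwald rearrangement with 1,2-hydride shift: BF3 should ionise the oxirane at the tertiary benzylic C3 (cation stabilised by the para-methoxy ring B), and the C4 hydrogen, fixed on the face opposite to the oxygen, migrates to C3 on that face as C4 becomes the carbonyl carbon, so ring B takes the face the oxygen held and C3 becomes (S) without an enol intermediate.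

Step 10
Reactants: 17 (3S)-7-methoxy-3-[4-methoxy-2-(triisopropylsilyloxy)phenyl]-6-(3-methylbut-2-enyl)chroman-4-one
Product: 18 (3S)-3-(2-hydroxy-4-methoxyphenyl)-7-methoxy-6-(3-methylbut-2-enyl)chroman-4-one
Conditions: HF·pyridine, pyridine, THF, 0 °C → rt
Reagents that add atoms: none
Why: Fluoride-mediated desilylation in a pyridine-buffered, non-basic medium cleaves the aryl silyl ether while the enolisable C3 centre and the prenyl double bond should remain untouched.

Compound list
1 | 5-bromo-2-hydroxy-4-methoxybenzaldehyde | COc1cc(O)c(C=O)cc1Br | starting material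
2 | tributyl(3-methylbut-2-enyl)stannane | CCCC[Sn](CCCC)(CCCC)CC=C(C)C | starting material
3 | 2-hydroxy-4-methoxy-5-(3-methylbut-2-enyl)benzaldehyde | COc1cc(O)c(C=O)cc1CC=C(C)C | intermediate
4 | paeonol, 1-(2-hydroxy-4-methoxyphenyl)ethanone | CC(=O)c1ccc(OC)cc1O | starting material
5 | 1-[4-methoxy-2-(triisopropylsilyloxy)phenyl]ethanone | CC(=O)c1ccc(OC)cc1O[Si](C(C)C)(C(C)C)C(C)C | intermediate
6 | triisopropyl{5-methoxy-2-[1-(trimethylsilyloxy)vinyl]phenoxy}silane (trimethylsilyl enol ether of 5, not isolated) | C=C(O[Si](C)(C)C)c1ccc(OC)cc1O[Si](C(C)C)(C(C)C)C(C)C | intermediate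
7 | 2-bromo-1-[4-methoxy-2-(triisopropylsilyloxy)phenyl]ethanone | O=C(CBr)c1ccc(OC)cc1O[Si](C(C)C)(C(C)C)C(C)C | intermediate
8 | rac-2-bromo-1-[4-methoxy-2-(triisopropylsilyloxy)phenyl]ethanol | OC(CBr)c1ccc(OC)cc1O[Si](C(C)C)(C(C)C)C(C)C | intermediate
9 | hexane-2,5-diol (one enantiomer, not meso) | CC(O)CCC(C)O | starting material
10 | hexane-2,5-diyl dimethanesulfonate (one enantiomer) | CC(OS(C)(=O)=O)CCC(C)OS(C)(=O)=O | intermediate
11 | trans-2,5-dimethylthiolane (one enantiomer; the SMILES omit the stereocentres of the thiolane, free or bound, and of its precursors 9 and 10) | CC1CCC(C)S1 | intermediate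
12 | trans-1-{2-bromo-1-[4-methoxy-2-(triisopropylsilyloxy)phenyl]ethyl}-2,5-dimethylthiolanium tetrafluoroborate (both epimers at the benzylic carbon) | CC1CCC(C)[S+]1C(CBr)c1ccc(OC)cc1O[Si](C(C)C)(C(C)C)C(C)C.F[B-](F)(F)F | intermediate
13 | trans-1-{1-[4-methoxy-2-(triisopropylsilyloxy)phenyl]vinyl}-2,5-dimethylthiolanium tetrafluoroborate (not isolated) | CC1CCC(C)[S+]1C(=C)c1ccc(OC)cc1O[Si](C(C)C)(C(C)C)C(C)C.F[B-](F)(F)F | intermediate
14 | sulfonium ylide: trans-2,5-dimethylthiolanium 2-[2-formyl-5-methoxy-4-(3-methylbut-2-enyl)phenoxy]-1-[4-methoxy-2-(triisopropylsilyloxy)phenyl]ethan-1-ide (not isolated) | CC1CCC(C)[S+]1[C-](COc1cc(OC)c(CC=C(C)C)cc1C=O)c1ccc(OC)cc1O[Si](C(C)C)(C(C)C)C(C)C | intermediate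
15 | betaine: (3R,4R)-3-(trans-2,5-dimethylthiolan-1-ium-1-yl)-7-methoxy-3-[4-methoxy-2-(triisopropylsilyloxy)phenyl]-6-(3-methylbut-2-enyl)chroman-4-olate, sulfur and alkoxide on opposite faces (not isolated) | CC1CCC(C)[S+]1[C@]2(c3ccc(OC)cc3O[Si](C(C)C)(C(C)C)C(C)C)COc3cc(OC)c(CC=C(C)C)cc3[C@H]2[O-] | intermediate
16 | (3S,4R)-3,4-epoxy-7-methoxy-3-[4-methoxy-2-(triisopropylsilyloxy)phenyl]-6-(3-methylbut-2-enyl)chromane (cis-fused oxirane; ring B and H-4 on the face opposite to the oxirane oxygen) | COc1ccc([C@]23COc4cc(OC)c(CC=C(C)C)cc4[C@H]2O3)c(O[Si](C(C)C)(C(C)C)C(C)C)c1 | intermediate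
17 | (3S)-7-methoxy-3-[4-methoxy-2-(triisopropylsilyloxy)phenyl]-6-(3-methylbut-2-enyl)chroman-4-one | COc1ccc([C@H]2COc3cc(OC)c(CC=C(C)C)cc3C2=O)c(O[Si](C(C)C)(C(C)C)C(C)C)c1 | intermediate
18 | (3S)-3-(2-hydroxy-4-methoxyphenyl)-7-methoxy-6-(3-methylbut-2-enyl)chroman-4-one | COc1ccc([C@H]2COc3cc(OC)c(CC=C(C)C)cc3C2=O)c(O)c1 | target

Total step count: 10.
Longest linear sequence: 7 steps (4 → 5 → 7 → 8 → 12 → 16 → 17 → 18; steps 2, 3, 4, 7, 8, 9 and 10).

Steps most likely to fail

First, step 8. The process at risk is loss of the 1-arylvinylsulfonium ion 13 (oligomerisation, addition of the amidine base, loss of the sulfide) before the hydrogen-bonded, weakly nucleophilic phenoxide of 3 adds to it. The fallback uses known chemistry and makes the O1–C2 bond first. It sets out from 3, which is alkylated with bromohydrin 8 (K2CO3, DMF, 60 °C; the bromohydrin closes to its oxirane and the phenoxide opens it at the CH2 terminus). This should give rac-2-{2-hydroxy-2-[4-methoxy-2-(triisopropylsilyloxy)phenyl]ethoxy}-4-methoxy-5-(3-methylbut-2-enyl)benzaldehyde F1. Dehydrative S-alkylation of sulfide 11 (whichever enantiomer leads to 16) with F1 and HBF4·OEt2, as in step 7, should give trans-1-{2-[2-formyl-5-methoxy-4-(3-methylbut-2-enyl)phenoxy]-1-[4-methoxy-2-(triisopropylsilyloxy)phenyl]ethyl}-2,5-dimethylthiolanium tetrafluoroborate F2. Deprotonation of F2 with KOt-Bu in THF at −78 °C generates ylide 14 directly, and intramolecular Corey–Chaykovsky epoxidation of the aldehyde returns to the route at 16.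

Second, step 9. The process at risk is competing ionisation at C4, whose cation is stabilised by O1 and the C7 methoxy group of ring A, followed by migration of ring B to a 4-arylchroman-3-one. A second risk is slow Lewis-acid enolisation of the product, which would erode the configuration at C3. The fallback replaces heterolytic by homolytic opening and sets out from 16. Cp2TiCl (trivalent titanium, from Cp2TiCl2 and Mn dust) with water as hydrogen-atom donor in THF should cleave the C3–O bond to the tertiary benzylic radical, a choice governed by radical and not cation stability. Hydrogen delivery anti to the titanium alkoxide should then give (3S,4S)-cis-7-methoxy-3-[4-methoxy-2-(triisopropylsilyloxy)phenyl]-6-(3-methylbut-2-enyl)chroman-4-ol F3. Any C3 epimer is a diastereomer and can be separated, because C4 is untouched. Oxidation of F3 with Dess–Martin periodinane buffered with NaHCO3 (CH2Cl2, 0 °C) returns to the route at 17.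

Third, step 7. The process at risk is proton loss or arene alkylation of the benzylic cation before the hindered sulfide traps it, together with acid-induced loss of the silyl group. The fallback forms the C–S bond by bromosulfonium addition to an alkene, without Brønsted acid, and sets out from 8. Reductive elimination with Zn dust in AcOH/THF should give the styrene triisopropyl(5-methoxy-2-vinylphenoxy)silane F4. Sulfide 11 and Br2 in CH2Cl2 at −40 °C form the bromosulfonium bromide, which adds across F4 with the sulfide opening the bromonium ion at the benzylic carbon. This should give trans-1-{2-bromo-1-[4-methoxy-2-(triisopropylsilyloxy)phenyl]ethyl}-2,5-dimethylthiolanium bromide F5. Anion exchange with AgBF4, which removes the nucleophilic bromide as its silver salt, returns to the route at 12.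

Further compounds
F1 | step 8 | rac-2-{2-hydroxy-2-[4-methoxy-2-(triisopropylsilyloxy)phenyl]ethoxy}-4-methoxy-5-(3-methylbut-2-enyl)benzaldehyde | O=Cc1cc(CC=C(C)C)c(OC)cc1OCC(O)c1ccc(OC)cc1O[Si](C(C)C)(C(C)C)C(C)C
F2 | step 8 | trans-1-{2-[2-formyl-5-methoxy-4-(3-methylbut-2-enyl)phenoxy]-1-[4-methoxy-2-(triisopropylsilyloxy)phenyl]ethyl}-2,5-dimethylthiolanium tetrafluoroborate | CC1CCC(C)[S+]1C(COc1cc(OC)c(CC=C(C)C)cc1C=O)c1ccc(OC)cc1O[Si](C(C)C)(C(C)C)C(C)C.F[B-](F)(F)F
F3 | step 9 | (3S,4S)-cis-7-methoxy-3-[4-methoxy-2-(triisopropylsilyloxy)phenyl]-6-(3-methylbut-2-enyl)chroman-4-ol | COc1ccc([C@H]2COc3cc(OC)c(CC=C(C)C)cc3[C@H]2O)c(O[Si](C(C)C)(C(C)C)C(C)C)c1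
F4 | step 7 | triisopropyl(5-methoxy-2-vinylphenoxy)silane | C=Cc1ccc(OC)cc1O[Si](C(C)C)(C(C)C)C(C)C
F5 | step 7 | trans-1-{2-bromo-1-[4-methoxy-2-(triisopropylsilyloxy)phenyl]ethyl}-2,5-dimethylthiolanium bromide | CC1CCC(C)[S+]1C(CBr)c1ccc(OC)cc1O[Si](C(C)C)(C(C)C)C(C)C.[Br-]
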